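## Structural features

The target is a C20 dibromo triol made of two carbocyclic parts joined through the secondary carbinol C7, which links C1' of ring A to C8 of a hydrindane. Ring A is a cyclohexane with a tertiary alcohol at C1', a gem-dimethyl group at C3' and an equatorial bromide at C4'. The hydrindane is a cyclopentane (C8–C9–C10–C11–C16) trans-fused to ring B (C11–C16), which carries an angular methyl at C11, an equatorial bromide at C12 and a methyl-bearing tertiary alcohol at C15. Seven of the eight stereocentres (C1', C7, C8, C16, C15, C11, C12) are contiguous and only C4' is remote. C11 is quaternary and C15 fully substituted, both flank the ring-fusion methine C16, and the C11 methyl and C15 hydroxyl stand 1,3-diaxial on one face of ring B. Fragile points are the two secondary bromides beside quaternary carbons (elimination, reduction, halogen–metal exchange), the two tertiary alcohols (dehydration) and the C7/C1' diol (pinacol-type shifts in strong acid). The real difficulty is the congested C11–C16–C15 triad with its trans fusion, the relay of configuration from C8 through C7 to C1', and equatorial bromine next to quaternary centres, where displacement is not an option. The key step uses the fact that ring B is oxygenated para at C12 and C15 with a methyl on C11, the pattern of the para-quinol of 2,4-dimethylphenol: the C15 oxygen guides C8 onto C16 and the C11/C12 enolate then takes up C10.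

## Logic of the disconnections

**C12–Br and C4'–Br, together with C13–H and C5'–H.** The C–Br bonds are kept and the neighbouring C–H bonds are cut, taking 34 through 33 back to 32. Both bromides are equatorial and neopentylic, so inversion chemistry is unrealistic; adding hydrogen to a bromoalkene is. Two stereocentres become flat carbons and both rings are treated in one operation. The forward step must deliver hydrogen axially at C12 and C4' and must not break C–Br.

**C–Br to C–O at C12 and C4'.** 32 goes back to 31, then 30, then 29. Each carbonyl has a single enolisable neighbour (C13, C5'), because C11 and C3' are quaternary, so the alkene position is unambiguous. The demand is that the three hydroxyls are masked during the enolate chemistry (30) and that the ketones can be unveiled from 28 without harming the diol.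

**C6'–H and the C1'–O relay.** 28 goes back to 27 and then 26. The tertiary carbinol C1' is drawn from an epoxide across C1'=C6', placed by the C7 hydroxyl. Ring A becomes a simple cyclohexene and C1' is controlled from C7. The forward steps need erythro-selective epoxidation, hydride attack at C6' only, and both carbonyls masked as dioxolanes.

**C7–H.** 26 goes back to 25, which comes from 24 by oxidation. Hydride addition to the C7 ketone gives the configuration that direct carbon addition to the aldehyde would not. The demand is 1,2-reduction under control of the C8 centre.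

**C7–C1'.** 24 is cut into 17 and 23. This is the convergent junction of the two halves. The coupling must be chemoselective for the aldehyde, tolerate a free tertiary alcohol and not epimerise C8.

**Ring A fragment.** 23 goes back to 22, 21 (through 20), 19 and 18: the C–OTf bond and the two C3'–CH3 bonds are cut. This reaches a catalogue cyclohexanone. The demands are gem-dimethylation beside the carbonyl that becomes C4' and kinetic enolisation of 22 away from the gem-dimethyl carbon.

**C7 oxidation level and C12 masking.** 17 goes back to 16, and 16 (through 15) to 14. No skeletal bond is cut. The C12 ketone must be ketalised without dehydrating the C15 alcohol.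

**C8–H and C9–H.** 14 goes back to 13. C8 becomes sp2 and its configuration is left to the C15 hydroxyl. Hydrogen must arrive syn to that hydroxyl against the steric bias of the C11 methyl.

**C8=C9.** 13 goes back to 12 by ring-closing metathesis. The cyclopentane is reduced to two alkenes on ring B, which must already be trans on C11 and C16.

**C8–C16 and C10–C11 (key).** 12 is cut into 4, 6 and 7. Two bonds and two stereocentres (C16, C11) come from one enone in one flask, and C15 and the C12 carbonyl arrive complete. The demands are syn delivery from the C15 alkoxide, 1,4-selectivity, and anti C-allylation of a single enolate. The precursors are refined in two ways: the alkoxide of 4 is pre-formed with a sacrificial base (10), and the alkenyl reagent is generated cold through 8 and 9, so that neither the reagent nor its silyl ether is wasted.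

**Precursors.** 4 goes back to 3, 2 and 1 (C15–O bond, then the ring hydrogens); 6 goes back to 5. The tertiary carbinol has no handle for classical resolution, hence chromatography.

## Other disconnections considered

Alternative 1: The cut is C1'–C2' of ring A. In the forward step SmI2 with HMPA would reduce the neopentyl iodide of the acyclic hydroxy ketone A1 and the resulting alkylsamarium would add to the C1' ketone to give the diol A2. In its favour, ring A closes late on a finished hydrindane, and C1' is set inside a rigid five-membered samarium chelate between the C7 oxygen and the C1' carbonyl. That is at least the equal of, and arguably tighter than, the open-chain A(1,2) relay used here, and it makes the carbinol and the ring in one step where the chosen plan needs epoxidation plus hydride opening. Against it, A1 is an α-oxygenated ketone: SmI2/HMPA tends to form the ketyl and cleave the α C–O bond faster than it reduces a neopentyl iodide, and the hindered six-ring Barbier closure competes with simple reduction. A1 also needs a seven-carbon chain with its own ketal and iodide built onto C7 after the C8-to-C7 induction problem has been solved anyway. Structurally A2 is just the C15 silyl ether of 28, so the endgame would be identical. Mechanistically a radical/ketyl process replaces two polar, directed steps. In step count the chain assembly should cost more than the four steps to 23, so no net saving is expected. The alternative says nothing about the hydrindane and would complement the chosen key step, not replace it.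

Alternative 2: The cuts are C11–C16, C8–C9 and C9–C10. Co2(CO)8 would complex the terminal alkyne of enyne A3 and, promoted by N-methylmorpholine N-oxide, cyclocarbonylation would give the bicyclic enone A4. In its favour, two rings and three C–C bonds form in one step from an acyclic precursor, and C15 could come from the terpene chiral pool without a resolution. On both counts it is better than the chosen key step, which closes no ring and depends on a chromatographic resolution. Against it here, the alkene is 1,1-disubstituted and must create the quaternary C11 while a six-membered ring closes, both of which slow Pauson–Khand reactions. The only control over C11 is the remote C15 centre across the forming ring. The tertiary propargylic ether is prone to ionise as its dicobalt complex. A4 also has a carbonyl at C9 that the target lacks, no carbon on C8 for C7, and C16 as an sp2 carbon, and reduction of such enones to trans-hydrindanes is notoriously biased toward cis. In the chosen plan the trans fusion is fixed by anti alkylation and C7 is built in. Once C9 deoxygenation, C7 introduction and fusion control are counted, the alternative is unlikely to be shorter.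

Alternative 3: The cut is C8–C16. Rh2(OAc)4 would decompose the diazo keto ester A5 and the carbenoid at C8 would insert into the equatorial C16–H bond to give the keto ester A6. In its favour, insertion is stereospecific with retention, so an equatorial tether and an equatorial C–H give the trans fusion directly, and C8 as a β-keto ester settles thermodynamically. The C12 bromide is already present, and C7 arrives at the acyl oxidation level, which would allow direct ketone formation with ring A and save the oxidation after step 14. On those two points it is better than the chosen plan. Against it, C16 is a methylene between two fully substituted carbons and β to the C15 silyloxy group, so it is both shielded and inductively deactivated. Five-membered insertion into C12–H or the C11 methyl, and ylide formation at the ether oxygen or at bromine, are open competitors with nothing in the substrate to exclude them. A6 carries an extra C9 ketone to be removed beside a secondary bromide. A5 presupposes a ring B with C11, C12 and C15 already set, which would itself need quinol chemistry and an early bromide that must survive diazo transfer. Each bond of the chosen key step is guided by a neighbouring group, whereas here site selectivity is unguarded, and in steps the alternative is not shorter.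

Key step: step 5

Assumption: 18 is taken as a catalogue compound, and the enantiomer of 3 collected in step 3 is assigned as R (4) by its chiroptical data before it is used.

## Route

Step 1
Reactants: 1 2,4-dimethylphenol
Product: 2 rac-4-hydroxy-2,4-dimethylcyclohexa-2,5-dien-1-one
Conditions: PhI(OAc)2, MeCN/H2O (3:1), 0 °C
Reagents that add atoms: water, O
Why: Oxidative dearomatisation: the iodane activates the phenol oxygen and water adds para, where the methyl group blocks rearomatisation, giving the para-quinol. C15 is formed racemic.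

Step 2
Reactants: 2 rac-4-hydroxy-2,4-dimethylcyclohexa-2,5-dien-1-one
Product: 3 rac-4-hydroxy-2,4-dimethylcyclohex-2-en-1-one
Conditions: H2 (1 atm), RhCl(PPh3)3 (cat.), benzene, rt
Reagents that add atoms: none
Why: Homogeneous hydrogenation with RhCl(PPh3)3 should reduce the unhindered disubstituted alkene and leave the methyl-bearing trisubstituted enone alkene, without hydrogenolysis of the tertiary allylic C–O bond.

Step 3
Reactants: 3 rac-4-hydroxy-2,4-dimethylcyclohex-2-en-1-one
Product: 4 (R)-4-hydroxy-2,4-dimethylcyclohex-2-en-1-one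
Conditions: preparative supercritical-fluid chromatography, amylose tris(3,5-dimethylphenylcarbamate) phase, CO2/MeOH
Reagents that add atoms: none
Why: Resolution by chiral chromatography; the lone stereocentre is a tertiary carbinol with no handle for salt formation or enzymatic acylation, so physical separation is the safest entry. The R enantiomer carries the C15 configuration of the target.

Step 4
Reactants: 5 2-bromoprop-2-en-1-ol
Product: 6 tert-butyl[(2-bromoprop-2-en-1-yl)oxy]dimethylsilane
Conditions: TBSCl, imidazole, CH2Cl2, 0 °C → rt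
Reagents that add atoms: tert-butyldimethylsilyl chloride, CC(C)(C)[Si](C)(C)Cl
Why: Standard silylation of a primary alcohol; the bulky silyl ether survives organometallic, metathesis and hydrogenation conditions.

Step 5
Reactants: 4 (R)-4-hydroxy-2,4-dimethylcyclohex-2-en-1-one; 6 tert-butyl[(2-bromoprop-2-en-1-yl)oxy]dimethylsilane; 7 3-bromoprop-1-ene
Product: 12 (2S,3S,4R)-2-allyl-3-[3-(tert-butyldimethylsilyloxy)prop-1-en-2-yl]-4-hydroxy-2,4-dimethylcyclohexan-1-one, via alkenyllithium 8 (not isolated), via alkenylmagnesium bromide 9 (not isolated), via chloromagnesium alkoxide 10 (not isolated), via magnesium enolate 11 (not isolated)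
Conditions: 6, t-BuLi (2 equiv), Et2O, −78 °C; MgBr2·OEt2, −78 °C; 4, t-BuMgCl (1 equiv), THF, −78 °C; combine, −78 → −20 °C; 7, DMPU, −20 °C → rt; aq. NH4Cl
Reagents that add atoms: none
Why: t-BuMgCl first turns the C15 hydroxyl of 4 into the chloromagnesium alkoxide 10, so that none of the alkenyl reagent is spent as a base, while 6 is converted at −78 °C through the lithium compound 8 into the Grignard reagent 9 (at this temperature and with magnesium as counter-ion neither silyl migration from oxygen to carbon nor loss of silanolate to an allene should compete). Reagent 9 aggregates with the alkoxide of 10 and is handed over within this aggregate to the neighbouring β-carbon C16, which is the known alkoxide-directed conjugate addition of organomagnesium reagents to 4-hydroxycyclohex-2-enones and needs no copper. Because the nucleophile arrives from the oxygen-bearing face, the new C8–C16 bond is cis to the C15 oxygen, so the resolved C15 centre fixes C16 (S). The remote C12 carbonyl cannot be reached from the alkoxide, which secures 1,4- over 1,2-addition, and the α-methyl group guarantees a single, regiodefined magnesium enolate 11 (C11=C12). Addition of 7 with DMPU then C-allylates 11 at C11, the closest known reaction type being the conjugate addition–enolate alkylation of 2-methylcyclohex-2-enones; the electrophile enters anti to the adjacent C16 substituent, which A(1,2) strain with the C11 methyl holds pseudoaxial, and this fixes the quaternary C11 (S) with allyl trans to C8. No ring is closed in this step; the two new alkenes are placed trans-diequatorial for the later metathesis. The selectivities needed (1,4 over 1,2, syn to oxygen, C- over O-allylation, anti alkylation without enolate equilibration) rest on the tethering alkoxide, on the soft allylic halide and on trapping the enolate as it is formed.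

Step 6
Reactants: 12 (2S,3S,4R)-2-allyl-3-[3-(tert-butyldimethylsilyloxy)prop-1-en-2-yl]-4-hydroxy-2,4-dimethylcyclohexan-1-one
Product: 13 (3aS,7R,7aS)-1-[(tert-butyldimethylsilyloxy)methyl]-7-hydroxy-3a,7-dimethyl-3,3a,5,6,7,7a-hexahydro-4H-inden-4-one
Conditions: second-generation Grubbs catalyst (5 mol %), CH2Cl2, 40 °C
Reagents that add atoms: none
Why: Ring-closing metathesis between the allyl group and the 1,1-disubstituted alkene, held trans-diequatorial on ring B, closes the cyclopentene with loss of ethene. The trans fusion is already fixed by step 5, and the free alcohol and ketone are tolerated.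

Step 7
Reactants: 13 (3aS,7R,7aS)-1-[(tert-butyldimethylsilyloxy)methyl]-7-hydroxy-3a,7-dimethyl-3,3a,5,6,7,7a-hexahydro-4H-inden-4-one
Product: 14 (1R,3aS,7R,7aS)-1-[(tert-butyldimethylsilyloxy)methyl]-7-hydroxy-3a,7-dimethyloctahydro-4H-inden-4-one
Conditions: H2 (1 atm), [Ir(cod)(PCy3)(py)]PF6 (10 mol %), CH2Cl2, rt
Reagents that add atoms: none
Why: Hydroxyl-directed hydrogenation: the cationic iridium centre binds the axial C15 hydroxyl, which is gauche to C8, and delivers H2 to the alkene face syn to oxygen. Hydrogen thus adds to C8 on the hydroxyl face and C7 ends trans to the C16–C15 bond (C8 R), against the steric bias of the angular methyl.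

Step 8
Reactants: 14 (1R,3aS,7R,7aS)-1-[(tert-butyldimethylsilyloxy)methyl]-7-hydroxy-3a,7-dimethyloctahydro-4H-inden-4-one
Product: 16 (1R,3aS,7R,7aS)-4,4-(ethylenedioxy)-1-(hydroxymethyl)-3a,7-dimethyloctahydro-1H-inden-7-ol, via dioxolane silyl ether 15 (not isolated)
Conditions: TMSOCH2CH2OTMS, TMSOTf (cat.), CH2Cl2, −78 → −20 °C; Et3N; then TBAF, THF, rt
Reagents that add atoms: 1,2-bis(trimethylsilyloxy)ethane, C[Si](C)(C)OCCO[Si](C)(C)C
Why: Silyl-transfer ketalisation masks the hindered C12 ketone under cold aprotic conditions that cannot dehydrate the tertiary alcohol; the ketal is needed because two hydride steps follow. Fluoride then cleaves the primary silyl ether and leaves the tertiary alcohol free whatever its state after the first stage.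

Step 9
Reactants: 16 (1R,3aS,7R,7aS)-4,4-(ethylenedioxy)-1-(hydroxymethyl)-3a,7-dimethyloctahydro-1H-inden-7-ol
Product: 17 (1R,3aS,7R,7aS)-4,4-(ethylenedioxy)-7-hydroxy-3a,7-dimethyloctahydro-1H-indene-1-carbaldehyde
Conditions: Dess–Martin periodinane, NaHCO3, CH2Cl2, 0 °C → rt
Reagents that add atoms: none
Why: Dess–Martin oxidation of the primary alcohol; the tertiary alcohol is inert and the buffer protects the ketal. C8 already has the thermodynamically preferred arrangement (formyl trans to the C16–C15 bond), so epimerisation is not a concern.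

Step 10
Reactants: 18 4-(tert-butyldimethylsilyloxy)cyclohexan-1-one
Product: 19 rac-4-(tert-butyldimethylsilyloxy)-2,2-dimethylcyclohexan-1-one
Conditions: KOt-Bu (2.5 equiv), MeI (3 equiv), THF, 0 °C → rt
Reagents that add atoms: iodomethane, CI
Why: Double α-methylation under equilibrating conditions: after the first alkylation the more substituted potassium enolate is the one that reacts, so the second methyl should go to the same carbon (future C3'). Regioisomers are removed by chromatography.

Step 11
Reactants: 19 rac-4-(tert-butyldimethylsilyloxy)-2,2-dimethylcyclohexan-1-one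
Product: 21 rac-6,6-dimethyl-1,4-dioxaspiro[4.5]decan-8-ol, via silyl ether ketal 20 (not isolated)
Conditions: HOCH2CH2OH, TsOH·H2O (cat.), benzene, reflux (Dean–Stark); then TBAF, THF, rt
Reagents that add atoms: ethane-1,2-diol, OCCO
Why: Acid-catalysed ketalisation with azeotropic removal of water masks the hindered carbonyl (future C4'); fluoride completes removal of the silyl ether and frees the hydroxyl at the future C1'.

Step 12
Reactants: 21 rac-6,6-dimethyl-1,4-dioxaspiro[4.5]decan-8-ol
Product: 22 6,6-dimethyl-1,4-dioxaspiro[4.5]decan-8-one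
Conditions: Dess–Martin periodinane, NaHCO3, CH2Cl2, rt
Reagents that add atoms: none
Why: Oxidation of the secondary alcohol to the ketone; this removes the only stereocentre of the fragment.

Step 13
Reactants: 22 6,6-dimethyl-1,4-dioxaspiro[4.5]decan-8-one
Product: 23 6,6-dimethyl-1,4-dioxaspiro[4.5]dec-8-en-8-yl trifluoromethanesulfonate
Conditions: LiN(i-Pr)2, THF, −78 °C; PhNTf2, −78 → 0 °C
Reagents that add atoms: N-phenylbis(trifluoromethanesulfonimide), O=S(=O)(N(c1ccccc1)S(=O)(=O)C(F)(F)F)C(F)(F)F
Why: Kinetic deprotonation by the bulky amide should occur at the methylene remote from the gem-dimethyl carbon, since the other α-methylene is neopentylic and shielded. Trapping with the triflimide gives the C1'=C6' enol triflate.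

Step 14
Reactants: 17 (1R,3aS,7R,7aS)-4,4-(ethylenedioxy)-7-hydroxy-3a,7-dimethyloctahydro-1H-indene-1-carbaldehyde; 23 6,6-dimethyl-1,4-dioxaspiro[4.5]dec-8-en-8-yl trifluoromethanesulfonate
Product: 24 [(1R,3aS,7R,7aS)-4,4-(ethylenedioxy)-7-hydroxy-3a,7-dimethyloctahydro-1H-inden-1-yl](6,6-dimethyl-1,4-dioxaspiro[4.5]dec-8-en-8-yl)methanol (both C7 epimers)
Conditions: CrCl2 (excess), NiCl2 (cat.), DMF, rt
Reagents that add atoms: none
Why: Nozaki–Hiyama–Kishi coupling: nickel activates the enol triflate and the alkenylchromium formed with divalent chromium adds only to the aldehyde, tolerating the free tertiary alcohol and both ketals without base that could epimerise C8. C7 is formed as a mixture (the Felkin–Anh sense for carbon addition is the undesired one) and is erased in step 15.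

Step 15
Reactants: 24 [(1R,3aS,7R,7aS)-4,4-(ethylenedioxy)-7-hydroxy-3a,7-dimethyloctahydro-1H-inden-1-yl](6,6-dimethyl-1,4-dioxaspiro[4.5]dec-8-en-8-yl)methanol (both C7 epimers)
Product: 25 [(1R,3aS,7R,7aS)-4,4-(ethylenedioxy)-7-hydroxy-3a,7-dimethyloctahydro-1H-inden-1-yl](6,6-dimethyl-1,4-dioxaspiro[4.5]dec-8-en-8-yl)methanone
Conditions: Dess–Martin periodinane, NaHCO3, CH2Cl2, 0 °C → rt
Reagents that add atoms: none
Why: Dess–Martin oxidation converges both carbinol epimers on one enone; the tertiary alcohol and the buffered ketals are unaffected.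

Step 16
Reactants: 25 [(1R,3aS,7R,7aS)-4,4-(ethylenedioxy)-7-hydroxy-3a,7-dimethyloctahydro-1H-inden-1-yl](6,6-dimethyl-1,4-dioxaspiro[4.5]dec-8-en-8-yl)methanone
Product: 26 (R)-[(1R,3aS,7R,7aS)-4,4-(ethylenedioxy)-7-hydroxy-3a,7-dimethyloctahydro-1H-inden-1-yl](6,6-dimethyl-1,4-dioxaspiro[4.5]dec-8-en-8-yl)methanol
Conditions: NaBH4, CeCl3·7H2O, MeOH, −78 °C
Reagents that add atoms: none
Why: Luche reduction gives clean 1,2-addition to the enone. By the Felkin–Anh model hydride attacks anti to C16, the largest substituent on C8, and past the C8 hydrogen, which should give C7 (R), the epimer that carbon addition to the aldehyde disfavours.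

Step 17
Reactants: 26 (R)-[(1R,3aS,7R,7aS)-4,4-(ethylenedioxy)-7-hydroxy-3a,7-dimethyloctahydro-1H-inden-1-yl](6,6-dimethyl-1,4-dioxaspiro[4.5]dec-8-en-8-yl)methanol
Product: 27 (R)-[(1R,3aS,7R,7aS)-4,4-(ethylenedioxy)-7-hydroxy-3a,7-dimethyloctahydro-1H-inden-1-yl][(1R,6R)-4,4-(ethylenedioxy)-3,3-dimethyl-7-oxabicyclo[4.1.0]heptan-1-yl]methanol
Conditions: VO(acac)2 (cat.), t-BuOOH, CH2Cl2, 0 °C → rt
Reagents that add atoms: tert-butyl hydroperoxide, CC(C)(C)OO
Why: Vanadium-catalysed hydroxyl-directed epoxidation of the allylic alcohol. A(1,2) strain between the C8 group on C7 and ring carbon C2' makes the C7 hydrogen eclipse C2', so oxygen is delivered to the face that gives the erythro epoxy alcohol (C1' R, C6' R); no other alkene is present.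

Step 18
Reactants: 27 (R)-[(1R,3aS,7R,7aS)-4,4-(ethylenedioxy)-7-hydroxy-3a,7-dimethyloctahydro-1H-inden-1-yl][(1R,6R)-4,4-(ethylenedioxy)-3,3-dimethyl-7-oxabicyclo[4.1.0]heptan-1-yl]methanol
Product: 28 (R)-[(1R)-4,4-(ethylenedioxy)-1-hydroxy-3,3-dimethylcyclohexyl][(1R,3aS,7R,7aS)-4,4-(ethylenedioxy)-7-hydroxy-3a,7-dimethyloctahydro-1H-inden-1-yl]methanol
Conditions: LiAlH4, THF, 0 → 50 °C
Reagents that add atoms: none
Why: Hydride opens the trisubstituted epoxide by SN2 attack at the secondary carbon C6' in the trans-diaxial sense; the fully substituted C1' is not attacked, so its C–O bond and configuration are retained. Both dioxolanes are inert to hydride.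

Step 19
Reactants: 28 (R)-[(1R)-4,4-(ethylenedioxy)-1-hydroxy-3,3-dimethylcyclohexyl][(1R,3aS,7R,7aS)-4,4-(ethylenedioxy)-7-hydroxy-3a,7-dimethyloctahydro-1H-inden-1-yl]methanol
Product: 29 (1R,3aS,7R,7aS)-7-hydroxy-1-{(R)-hydroxy[(1R)-1-hydroxy-3,3-dimethyl-4-oxocyclohexyl]methyl}-3a,7-dimethyloctahydro-4H-inden-4-one
Conditions: 1 M aq. HCl, THF, rt
Reagents that add atoms: water, O
Why: Acid-catalysed hydrolysis removes both dioxolanes in one operation; dilute acid at room temperature should leave the tertiary alcohols and the vicinal diol untouched.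

Step 20
Reactants: 29 (1R,3aS,7R,7aS)-7-hydroxy-1-{(R)-hydroxy[(1R)-1-hydroxy-3,3-dimethyl-4-oxocyclohexyl]methyl}-3a,7-dimethyloctahydro-4H-inden-4-one
Product: 30 tris(trimethylsilyl) ether of 29 (C7, C15 and C1' oxygens silylated)
Conditions: 1-(trimethylsilyl)imidazole, CH2Cl2, 40 °C
Reagents that add atoms: 1-(trimethylsilyl)imidazole, C[Si](C)(C)n1ccnc1
Why: This strong silyl donor caps all three hydroxyls, the two hindered tertiary ones included, and does not enolise ketones. The capping keeps alkoxides out of the triflation.

Step 21
Reactants: 30 tris(trimethylsilyl) ether of 29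
Product: 31 bis(enol triflate) of 30 (C12=C13 in ring B; C4'=C5' in ring A)
Conditions: KN(SiMe3)2 (3 equiv), PhNTf2 (3 equiv), THF, −78 → 0 °C
Reagents that add atoms: N-phenylbis(trifluoromethanesulfonimide), O=S(=O)(N(c1ccccc1)S(=O)(=O)C(F)(F)F)C(F)(F)F
Why: Enolate O-triflation; each ketone can enolise to one side only (C13, C5') because C11 and C3' are quaternary, so both enol triflates are regiodefined.

Step 22
Reactants: 31 bis(enol triflate) of 30
Product: 32 bis(alkenyl bromide): tris(trimethylsilyl) ether with C12(Br)=C13 and C4'(Br)=C5'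
Conditions: Ni(OAc)2·4H2O (cat.), 1,5-cyclooctadiene, Zn (cat.), LiBr, DMA/THF, rt
Reagents that add atoms: lithium bromide, [Li+].[Br-]
Why: Nickel-catalysed halogenation of enol triflates: zerovalent nickel inserts into C–OTf, triflate is exchanged for bromide on the metal and C–Br reductive elimination follows. The mild, neutral conditions suit hindered enol triflates and silyl ethers.

Step 23
Reactants: 32 bis(alkenyl bromide)
Product: 34 (R)-[(1R,4S)-4-bromo-1-hydroxy-3,3-dimethylcyclohexyl][(1R,3aS,4S,7R,7aS)-4-bromo-7-hydroxy-3a,7-dimethyloctahydro-1H-inden-1-yl]methanol (CNP0193924.1), via tris(trimethylsilyl) dibromide 33 (not isolated)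
Conditions: Mn(dpm)3 (cat., dpm = 2,2,6,6-tetramethylheptane-3,5-dionate), PhSiH3, t-BuOOH, i-PrOH, rt; then 1 M aq. HCl, THF, rt
Reagents that add atoms: none
Why: Metal-hydride hydrogen-atom-transfer hydrogenation: the manganese hydride gives a hydrogen atom to C13 and C5', and the bromine-stabilised radicals at C12 and C4' take the second hydrogen along the axial trajectory anti to the axial methyl on the neighbouring quaternary carbon, leaving both bromines equatorial (C12 S, C4' S). This radical hydrogenation of haloalkenes keeps C–Br intact, unlike hydrogenation over palladium. Dilute acid then removes the three trimethylsilyl ethers in the same flask.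

## Compound list

1 | 2,4-dimethylphenol | Cc1ccc(O)c(C)c1 | starting material
2 | rac-4-hydroxy-2,4-dimethylcyclohexa-2,5-dien-1-one | CC1=CC(C)(O)C=CC1=O | intermediate
3 | rac-4-hydroxy-2,4-dimethylcyclohex-2-en-1-one | CC1=CC(C)(O)CCC1=O | intermediate
4 | (R)-4-hydroxy-2,4-dimethylcyclohex-2-en-1-one | O=C1CC[C@@](C)(O)C=C1C | intermediate
5 | 2-bromoprop-2-en-1-ol | C=C(Br)CO | starting material
6 | tert-butyl[(2-bromoprop-2-en-1-yl)oxy]dimethylsilane | C=C(Br)CO[Si](C)(C)C(C)(C)C | intermediate
7 | 3-bromoprop-1-ene | C=CCBr | starting material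
8 | [3-(tert-butyldimethylsilyloxy)prop-1-en-2-yl]lithium | [Li]C(=C)CO[Si](C)(C)C(C)(C)C | intermediate
9 | [3-(tert-butyldimethylsilyloxy)prop-1-en-2-yl]magnesium bromide | Br[Mg]C(=C)CO[Si](C)(C)C(C)(C)C | intermediate
10 | chloromagnesium (R)-1,3-dimethyl-4-oxocyclohex-2-en-1-olate | O=C1CC[C@@](C)(O[Mg]Cl)C=C1C | intermediate
11 | magnesium enolate: C1 bromomagnesium enolate and C4 chloromagnesium alkoxide of (3S,4R)-3-[3-(tert-butyldimethylsilyloxy)prop-1-en-2-yl]-2,4-dimethylcyclohex-1-ene-1,4-diol | CC1=C(O[Mg]Br)CC[C@@](C)(O[Mg]Cl)[C@H]1C(=C)CO[Si](C)(C)C(C)(C)C | intermediate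
12 | (2S,3S,4R)-2-allyl-3-[3-(tert-butyldimethylsilyloxy)prop-1-en-2-yl]-4-hydroxy-2,4-dimethylcyclohexan-1-one | C=CC[C@]1(C)C(=O)CC[C@@](C)(O)[C@H]1C(=C)CO[Si](C)(C)C(C)(C)C | intermediate
13 | (3aS,7R,7aS)-1-[(tert-butyldimethylsilyloxy)methyl]-7-hydroxy-3a,7-dimethyl-3,3a,5,6,7,7a-hexahydro-4H-inden-4-one | CC(C)(C)[Si](C)(C)OCC1=CC[C@]2(C)C(=O)CC[C@@](C)(O)[C@@H]12 | intermediate
14 | (1R,3aS,7R,7aS)-1-[(tert-butyldimethylsilyloxy)methyl]-7-hydroxy-3a,7-dimethyloctahydro-4H-inden-4-one | CC(C)(C)[Si](C)(C)OC[C@@H]1CC[C@]2(C)C(=O)CC[C@@](C)(O)[C@@H]12 | intermediate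
15 | (1R,3aS,7R,7aS)-1-[(tert-butyldimethylsilyloxy)methyl]-4,4-(ethylenedioxy)-3a,7-dimethyloctahydro-1H-inden-7-ol | CC(C)(C)[Si](C)(C)OC[C@@H]1CC[C@]2(C)C3(OCCO3)CC[C@@](C)(O)[C@@H]12 | intermediate
16 | (1R,3aS,7R,7aS)-4,4-(ethylenedioxy)-1-(hydroxymethyl)-3a,7-dimethyloctahydro-1H-inden-7-ol | OC[C@@H]1CC[C@]2(C)C3(OCCO3)CC[C@@](C)(O)[C@@H]12 | intermediate
17 | (1R,3aS,7R,7aS)-4,4-(ethylenedioxy)-7-hydroxy-3a,7-dimethyloctahydro-1H-indene-1-carbaldehyde | O=C[C@@H]1CC[C@]2(C)C3(OCCO3)CC[C@@](C)(O)[C@@H]12 | intermediate
18 | 4-(tert-butyldimethylsilyloxy)cyclohexan-1-one | O=C1CCC(O[Si](C)(C)C(C)(C)C)CC1 | starting material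
19 | rac-4-(tert-butyldimethylsilyloxy)-2,2-dimethylcyclohexan-1-one | O=C1CCC(O[Si](C)(C)C(C)(C)C)CC1(C)C | intermediate
20 | rac-tert-butyl[(6,6-dimethyl-1,4-dioxaspiro[4.5]decan-8-yl)oxy]dimethylsilane | CC1(C)CC(O[Si](C)(C)C(C)(C)C)CCC12OCCO2 | intermediate
21 | rac-6,6-dimethyl-1,4-dioxaspiro[4.5]decan-8-ol | CC1(C)CC(O)CCC12OCCO2 | intermediate
22 | 6,6-dimethyl-1,4-dioxaspiro[4.5]decan-8-one | CC1(C)CC(=O)CCC12OCCO2 | intermediate
23 | 6,6-dimethyl-1,4-dioxaspiro[4.5]dec-8-en-8-yl trifluoromethanesulfonate | CC1(C)CC(OS(=O)(=O)C(F)(F)F)=CCC12OCCO2 | intermediate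
24 | [(1R,3aS,7R,7aS)-4,4-(ethylenedioxy)-7-hydroxy-3a,7-dimethyloctahydro-1H-inden-1-yl](6,6-dimethyl-1,4-dioxaspiro[4.5]dec-8-en-8-yl)methanol, both C7 epimers | CC1(C)CC(=CCC12OCCO2)C(O)[C@@H]3CC[C@]4(C)C5(OCCO5)CC[C@@](C)(O)[C@@H]34 | intermediate
25 | [(1R,3aS,7R,7aS)-4,4-(ethylenedioxy)-7-hydroxy-3a,7-dimethyloctahydro-1H-inden-1-yl](6,6-dimethyl-1,4-dioxaspiro[4.5]dec-8-en-8-yl)methanone | CC1(C)CC(=CCC12OCCO2)C(=O)[C@@H]3CC[C@]4(C)C5(OCCO5)CC[C@@](C)(O)[C@@H]34 | intermediate
26 | (R)-[(1R,3aS,7R,7aS)-4,4-(ethylenedioxy)-7-hydroxy-3a,7-dimethyloctahydro-1H-inden-1-yl](6,6-dimethyl-1,4-dioxaspiro[4.5]dec-8-en-8-yl)methanol | CC1(C)CC(=CCC12OCCO2)[C@H](O)[C@@H]3CC[C@]4(C)C5(OCCO5)CC[C@@](C)(O)[C@@H]34 | intermediate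
27 | (R)-[(1R,3aS,7R,7aS)-4,4-(ethylenedioxy)-7-hydroxy-3a,7-dimethyloctahydro-1H-inden-1-yl][(1R,6R)-4,4-(ethylenedioxy)-3,3-dimethyl-7-oxabicyclo[4.1.0]heptan-1-yl]methanol | CC1(C)C[C@@]2(O[C@@H]2CC13OCCO3)[C@H](O)[C@@H]4CC[C@]5(C)C6(OCCO6)CC[C@@](C)(O)[C@@H]45 | intermediate
28 | (R)-[(1R)-4,4-(ethylenedioxy)-1-hydroxy-3,3-dimethylcyclohexyl][(1R,3aS,7R,7aS)-4,4-(ethylenedioxy)-7-hydroxy-3a,7-dimethyloctahydro-1H-inden-1-yl]methanol | CC1(C)C[C@@](O)([C@H](O)[C@@H]2CC[C@]3(C)C4(OCCO4)CC[C@@](C)(O)[C@@H]23)CCC15OCCO5 | intermediate
29 | (1R,3aS,7R,7aS)-7-hydroxy-1-{(R)-hydroxy[(1R)-1-hydroxy-3,3-dimethyl-4-oxocyclohexyl]methyl}-3a,7-dimethyloctahydro-4H-inden-4-one | CC1(C)C[C@@](O)([C@H](O)[C@@H]2CC[C@]3(C)C(=O)CC[C@@](C)(O)[C@@H]23)CCC1=O | intermediate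
30 | tris(trimethylsilyl) ether of 29 (C7, C15, C1' oxygens) | CC1(C)C[C@@](O[Si](C)(C)C)([C@H](O[Si](C)(C)C)[C@@H]2CC[C@]3(C)C(=O)CC[C@@](C)(O[Si](C)(C)C)[C@@H]23)CCC1=O | intermediate
31 | bis(enol triflate) of 30 (C12=C13; C4'=C5') | CC1(C)C[C@@](O[Si](C)(C)C)([C@H](O[Si](C)(C)C)[C@@H]2CC[C@]3(C)C(OS(=O)(=O)C(F)(F)F)=CC[C@@](C)(O[Si](C)(C)C)[C@@H]23)CC=C1OS(=O)(=O)C(F)(F)F | intermediate
32 | bis(alkenyl bromide), tris(trimethylsilyl) ether (C12(Br)=C13; C4'(Br)=C5') | CC1(C)C[C@@](O[Si](C)(C)C)([C@H](O[Si](C)(C)C)[C@@H]2CC[C@]3(C)C(Br)=CC[C@@](C)(O[Si](C)(C)C)[C@@H]23)CC=C1Br | intermediate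
33 | tris(trimethylsilyl) ether of 34 | CC1(C)C[C@@](O[Si](C)(C)C)([C@H](O[Si](C)(C)C)[C@@H]2CC[C@]3(C)[C@@H](Br)CC[C@@](C)(O[Si](C)(C)C)[C@@H]23)CC[C@@H]1Br | intermediate
34 | (R)-[(1R,4S)-4-bromo-1-hydroxy-3,3-dimethylcyclohexyl][(1R,3aS,4S,7R,7aS)-4-bromo-7-hydroxy-3a,7-dimethyloctahydro-1H-inden-1-yl]methanol (CNP0193924.1) | CC1(C)C[C@@](O)([C@H](O)[C@@H]2CC[C@]3(C)[C@@H](Br)CC[C@@](C)(O)[C@@H]23)CC[C@@H]1Br | target

## Step count and risk

Total step count: 23 (main line 19, ring A fragment 4). Longest linear sequence: 18 steps (1–3, 5–9, 14–23).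

Least certain steps:

**Step 5 (key).** The alkoxide aggregate may fail to deliver the alkenyl group, which would give competing 1,2-addition or undirected conjugate addition. The magnesium enolate may also be C-allylated too slowly, allowing proton transfer, enolate equilibration or O-allylation, and the face selectivity of allylation may erode because the axial C15 methyl lies on the face the electrophile must use. Fallback: separate the two bond formations and change the enolate counter-ion. Setting out from 4, the same directed addition of 9 is quenched with Me3SiCl/Et3N to isolate the bis(trimethylsilyl) enol ether F1. MeLi in THF then releases the lithium enolate, which is C-allylated with 7 in the presence of HMPA to the C15 trimethylsilyl ether of the allyl ketone F2. Dilute acid removes that silyl ether and the route is rejoined at 12.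

**Step 7.** Facial selectivity may be poor if steric approach anti to the angular methyl competes with hydroxyl-directed delivery, or the hindered alkene may react slowly with deactivation of the iridium catalyst. Fallback: rely on thermodynamics at C8 instead of direction. From 13, undirected hydrogenation (H2, Pd/C, EtOAc) is expected to give mainly the C8-epimeric silyl ether F3. The operations of steps 8 and 9 carry it through the C8-epimeric dioxolane F4 and the C8-epimeric diol F5 to the C8-epimeric aldehyde F6. Base (DBU, CH2Cl2) then epimerises the formyl-bearing carbon to the more stable arrangement trans to the C16–C15 bond, which is 17.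

**Step 16.** Hydride attack may show weak Felkin–Anh control, since the two ring substituents on C8 differ less than an open-chain model suggests, or conjugate reduction may intervene. Fallback: invert the wrong carbinol, not reduce the ketone. From 24, the (7S) allylic alcohol F7 is separated and subjected to Mitsunobu inversion with 4-nitrobenzoic acid, DIAD and PPh3 to the (7R) 4-nitrobenzoate F8. Methanolysis (K2CO3, MeOH) gives 26.

**Step 22.** Oxidative addition may be slow at enol triflates flanked by quaternary carbons, with reduction to the alkenes or loss of silyl groups taking over. Fallback: a Barton-type route that needs no triflates or protecting groups. From 29, hydrazine hydrate/Et3N in hot ethanol gives the bis(hydrazone) F9. N-bromosuccinimide with 2-tert-butyl-1,1,3,3-tetramethylguanidine converts it to the bis(alkenyl bromide) triol F10, and the hydrogen-atom-transfer hydrogenation of step 23 then leads directly to 34.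

**Step 23.** Hydrogen-atom transfer to the bromine-bearing carbon followed by loss of a bromine atom would cause debromination, and incomplete axial selectivity in the second hydrogen transfer at either ring would give an axial bromide. Fallback: concerted syn hydrogenation from the less hindered face with a different mechanism. From 32, H2 with [Ir(cod)(PCy3)(py)]PF6 in CH2Cl2 is used; the silylated oxygens do not direct, so hydrogen should add anti to the axial methyl groups. This gives 33, which rejoins the route at the acid desilylation to 34. This fallback makes no compound outside the list (F0).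

## Further compounds

F1 | step 5 | (3S,4R)-bis(trimethylsilyl) enol ether: {[3-(tert-butyldimethylsilyloxy)prop-1-en-2-yl]-2,4-dimethylcyclohex-1-ene-1,4-diyl}bis(oxy)bis(trimethylsilane) | CC1=C(O[Si](C)(C)C)CC[C@@](C)(O[Si](C)(C)C)[C@H]1C(=C)CO[Si](C)(C)C(C)(C)C
F2 | step 5 | (2S,3S,4R)-2-allyl-3-[3-(tert-butyldimethylsilyloxy)prop-1-en-2-yl]-2,4-dimethyl-4-(trimethylsilyloxy)cyclohexan-1-one | C=CC[C@]1(C)C(=O)CC[C@@](C)(O[Si](C)(C)C)[C@H]1C(=C)CO[Si](C)(C)C(C)(C)C
F3 | step 7 | (1S,3aS,7R,7aS)-1-[(tert-butyldimethylsilyloxy)methyl]-7-hydroxy-3a,7-dimethyloctahydro-4H-inden-4-one (C8 epimer of 14) | CC(C)(C)[Si](C)(C)OC[C@H]1CC[C@]2(C)C(=O)CC[C@@](C)(O)[C@@H]12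
F4 | step 7 | (1S,3aS,7R,7aS)-1-[(tert-butyldimethylsilyloxy)methyl]-4,4-(ethylenedioxy)-3a,7-dimethyloctahydro-1H-inden-7-ol (C8 epimer of 15) | CC(C)(C)[Si](C)(C)OC[C@H]1CC[C@]2(C)C3(OCCO3)CC[C@@](C)(O)[C@@H]12
F5 | step 7 | (1S,3aS,7R,7aS)-4,4-(ethylenedioxy)-1-(hydroxymethyl)-3a,7-dimethyloctahydro-1H-inden-7-ol (C8 epimer of 16) | OC[C@H]1CC[C@]2(C)C3(OCCO3)CC[C@@](C)(O)[C@@H]12
F6 | step 7 | (1S,3aS,7R,7aS)-4,4-(ethylenedioxy)-7-hydroxy-3a,7-dimethyloctahydro-1H-indene-1-carbaldehyde (C8 epimer of 17) | O=C[C@H]1CC[C@]2(C)C3(OCCO3)CC[C@@](C)(O)[C@@H]12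
F7 | step 16 | (S)-[(1R,3aS,7R,7aS)-4,4-(ethylenedioxy)-7-hydroxy-3a,7-dimethyloctahydro-1H-inden-1-yl](6,6-dimethyl-1,4-dioxaspiro[4.5]dec-8-en-8-yl)methanol (C7 epimer of 26) | CC1(C)CC(=CCC12OCCO2)[C@@H](O)[C@@H]3CC[C@]4(C)C5(OCCO5)CC[C@@](C)(O)[C@@H]34
F8 | step 16 | 4-nitrobenzoate of 26 at the C7 oxygen | CC1(C)CC(=CCC12OCCO2)[C@H](OC(=O)c6ccc(cc6)[N+](=O)[O-])[C@@H]3CC[C@]4(C)C5(OCCO5)CC[C@@](C)(O)[C@@H]34
F9 | step 22 | bis(hydrazone) of 29 (C12 and C4') | CC1(C)C[C@@](O)([C@H](O)[C@@H]2CC[C@]3(C)C(=NN)CC[C@@](C)(O)[C@@H]23)CCC1=NN
F10 | step 22 | bis(alkenyl bromide) triol (C12(Br)=C13; C4'(Br)=C5'; free C7, C15, C1' hydroxyls) | CC1(C)C[C@@](O)([C@H](O)[C@@H]2CC[C@]3(C)C(Br)=CC[C@@](C)(O)[C@@H]23)CC=C1Br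
F0 | step 23 | none | none
A1 | alternative 1 | (1R)-1-hydroxy-1-[(1R,3aS,7R,7aS)-4,4-(ethylenedioxy)-3a,7-dimethyl-7-(triethylsilyloxy)octahydro-1H-inden-1-yl]-5,5-(ethylenedioxy)-7-iodo-6,6-dimethylheptan-2-one | ICC(C)(C)C1(OCCO1)CCC(=O)[C@H](O)[C@@H]2CC[C@]3(C)C4(OCCO4)CC[C@@](C)(O[Si](CC)(CC)CC)[C@@H]23
A2 | alternative 1 | ring A diol with C4' and C12 dioxolanes and C15 triethylsilyl ether (C15 silyl ether of 28) | CC1(C)C[C@@](O)([C@H](O)[C@@H]2CC[C@]3(C)C4(OCCO4)CC[C@@](C)(O[Si](CC)(CC)CC)[C@@H]23)CCC15OCCO5
A3 | alternative 2 | (R)-2-[3-(methoxymethoxy)-3-methylpent-4-yn-1-yl]-2-(prop-1-en-2-yl)-1,3-dioxolane | C#C[C@](C)(OCOC)CCC1(OCCO1)C(C)=C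
A4 | alternative 2 | bicyclic cyclopentenone with quaternary C11, C12 dioxolane and C15 methoxymethyl ether | O=C1C[C@]3(C)C4(OCCO4)CC[C@@](C)(OCOC)C3=C1
A5 | alternative 3 | methyl 4-[(1R,2S,5R)-2-bromo-1,5-dimethyl-5-(trimethylsilyloxy)cyclohexyl]-2-diazo-3-oxobutanoate | COC(=O)C(=[N+]=[N-])C(=O)C[C@]1(C)[C@@H](Br)CC[C@@](C)(O[Si](C)(C)C)C1
A6 | alternative 3 | trans-hydrindane β-keto ester with C12 bromide and C15 trimethylsilyl ether | COC(=O)[C@@H]2C(=O)C[C@]3(C)[C@@H](Br)CC[C@@](C)(O[Si](C)(C)C)[C@@H]23
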